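Everything rests on cutting the pyran ring at C1–C9 and O2–C3. The target offers a handle for this. C1 has O2 and C9 as neighbours, and O8, the tertiary hydroxyl on C8 of the cyclopentane ring, points to the α face, the face on which C9 holds C1. A glyoxylate ester on O8 therefore places the aldehyde C1=O2 beneath the diene C9=C5–C4=C3. Heating joins them in one operation: both bonds form, the pyran ring and a temporary γ-lactone close, and C9 is set. The precursor is a 1-(alk-1-en-2-yl)cyclopentene with the glyoxylate on its tertiary allylic O8, a PMB ether on O7 and TBS ethers on O10 and O11.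

Key step: step 12

Assumption: iridoid numbering (C1, O2, C3 to C11) is kept for every intermediate, β is the face of H5 and H9, and the spiro-epoxide carbon C4 of 31, which is erased in step 24, is drawn as the β-oxide.
Abbreviations: PMB = 4-methoxybenzyl, TBS = tert-butyldimethylsilyl, DMP = Dess–Martin periodinane, NBSH = 2-nitrobenzenesulfonylhydrazide, DEAD = diethyl azodicarboxylate.

Step 1
Reactants: 1 2-deoxy-D-ribose; 2 dimethyl (1-diazo-2-oxopropyl)phosphonate
Product: 3 (2R,3S)-hex-5-yne-1,2,3-triol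
Conditions: K2CO3, MeOH, rt
Reagents that add atoms: dimethyl (1-diazo-2-oxopropyl)phosphonate 2, CC(=O)C(=[N+]=[N-])P(=O)(OC)OC
Why: The Ohira–Bestmann homologation acts on the open-chain aldehyde in equilibrium with the lactol and turns CHO into C≡CH (C5≡C4) without touching the carbinol carbons that become C7 and C8.

Step 2
Reactants: 3 (2R,3S)-hex-5-yne-1,2,3-triol
Product: 4 (2R,4S,5R)-2-(4-methoxyphenyl)-4-(prop-2-yn-1-yl)-1,3-dioxan-5-ol
Conditions: 4-MeOC6H4CH(OMe)2, camphorsulfonic acid (cat.), CH2Cl2, rt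
Reagents that add atoms: 4-methoxybenzaldehyde dimethyl acetal, COc1ccc(C(OC)OC)cc1
Why: Thermodynamic acetalisation with an aryl aldehyde acetal prefers the six-membered 1,3-dioxane across O7 and O10, here an all-equatorial chair that also fixes the acetal carbon, and so leaves only O8 free.

Step 3
Reactants: 4 (2R,4S,5R)-2-(4-methoxyphenyl)-4-(prop-2-yn-1-yl)-1,3-dioxan-5-ol
Product: 5 (2R,4S,5R)-4-(4-hydroxybut-2-yn-1-yl)-2-(4-methoxyphenyl)-1,3-dioxan-5-ol
Conditions: n-BuLi (2.2 equiv), THF, −78 °C; (CH2O)n, to rt; then H2O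
Reagents that add atoms: paraformaldehyde (formaldehyde), C=O
Why: Double deprotonation followed by hydroxymethylation of the lithium acetylide with formaldehyde adds C11, the alkoxide on O8 being only a spectator.

Step 4
Reactants: 5 (2R,4S,5R)-4-(4-hydroxybut-2-yn-1-yl)-2-(4-methoxyphenyl)-1,3-dioxan-5-ol
Product: 6 (2R,3S)-3-(4-methoxybenzyloxy)hept-5-yne-1,2,7-triol
Conditions: i-Bu2AlH (5 equiv), CH2Cl2, −78 to 0 °C; then H2O
Reagents that add atoms: none
Why: In the reductive opening of the p-methoxybenzylidene acetal, i-Bu2AlH binds the less hindered primary oxygen O10 and cleaves its acetal bond, which leaves the PMB group on the secondary O7, where it can later be removed on its own.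

Step 5
Reactants: 6 (2R,3S)-3-(4-methoxybenzyloxy)hept-5-yne-1,2,7-triol
Product: 7 (2R,3S)-1,7-bis(tert-butyldimethylsilyloxy)-3-(4-methoxybenzyloxy)hept-5-yn-2-ol
Conditions: TBSCl (2.1 equiv), imidazole, CH2Cl2, 0 °C
Reagents that add atoms: tert-butyldimethylsilyl chloride, CC(C)(C)[Si](C)(C)Cl
Why: Sterically selective silylation protects the two primary hydroxyls (O10 and O11) and leaves the flanked secondary O8–H.

Step 6
Reactants: 7 (2R,3S)-1,7-bis(tert-butyldimethylsilyloxy)-3-(4-methoxybenzyloxy)hept-5-yn-2-ol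
Product: 8 (3S)-1,7-bis(tert-butyldimethylsilyloxy)-3-(4-methoxybenzyloxy)hept-5-yn-2-one
Conditions: DMP, CH2Cl2, rt
Reagents that add atoms: none
Why: Dess–Martin oxidation gives the C8 ketone under near-neutral conditions that should not epimerise the α-alkoxy centre C7.

Step 7
Reactants: 8 (3S)-1,7-bis(tert-butyldimethylsilyloxy)-3-(4-methoxybenzyloxy)hept-5-yn-2-one
Product: 9 (3R,4S)-8-(tert-butyldimethylsilyloxy)-3-[(tert-butyldimethylsilyloxy)methyl]-4-(4-methoxybenzyloxy)oct-1-en-6-yn-3-ol
Conditions: CH2=CHMgBr, THF, −78 °C; then H2O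
Reagents that add atoms: vinylmagnesium bromide, C=C[Mg]Br
Why: In this Cram-chelate Grignard addition magnesium bridges the ketone oxygen and the PMB ether oxygen O7 (the silyl ether O10 does not chelate), so the vinyl group (C9 and the future C3) attacks the face next to H7 and sets C8 as 8R.

Step 8
Reactants: 9 (3R,4S)-8-(tert-butyldimethylsilyloxy)-3-[(tert-butyldimethylsilyloxy)methyl]-4-(4-methoxybenzyloxy)oct-1-en-6-yn-3-ol
Product: 10 dienol (1R,5S)-1-[(tert-butyldimethylsilyloxy)methyl]-3-[3-(tert-butyldimethylsilyloxy)prop-1-en-2-yl]-5-(4-methoxybenzyloxy)cyclopent-2-en-1-ol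
Conditions: second-generation Grubbs catalyst RuCl2(=CHPh)(PCy3)(H2IMes) (5 mol %), CH2Cl2, reflux
Reagents that add atoms: none
Why: Ring-closing enyne metathesis of the 1,6-enyne in the exo mode closes the cyclopentene (C9=C5) and moves the terminal CH2 of the vinyl group onto C4 as C3, creating no stereocentre.

Step 9
Reactants: 10 dienol; 11 acetoxyacetyl chloride
Product: 12 O8 acetoxyacetate of dienol 10
Conditions: pyridine, DMAP (cat.), CH2Cl2, 0 °C to rt
Reagents that add atoms: acetoxyacetyl chloride 11, CC(=O)OCC(=O)Cl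
Why: DMAP-catalysed acylation of the tertiary allylic alcohol with a reactive acid chloride brings in C1 and the tether carbonyl as a masked glycolate, since glyoxylic acid itself does not esterify hindered alcohols cleanly.

Step 10
Reactants: 12 O8 acetoxyacetate
Product: 13 O8 glycolate (hydroxyacetate) of dienol 10
Conditions: K2CO3 (0.2 equiv), MeOH, 0 °C
Reagents that add atoms: none
Why: Base-catalysed (Zemplén-type) methanolysis removes the open primary acetate much faster than the crowded ester of the tertiary alcohol.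

Step 11
Reactants: 13 O8 glycolate
Product: 14 O8 glyoxylate (oxoacetate) of dienol 10, the cycloaddition precursor
Conditions: DMP, CH2Cl2, rt; filtration through Celite, no aqueous work-up
Reagents that add atoms: none
Why: Dess–Martin oxidation of the glycolate delivers the aldehyde in anhydrous form, free of the hydrate that aqueous routes to glyoxylates give.

Step 12
Reactants: 14 O8 glyoxylate of dienol 10
Product: 15 tricyclic cycloadduct (pyran with C4=C5, O8–C(=O)–C1 γ-lactone on the α face, H1 β, H9 β)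
Conditions: toluene (0.005 M), BHT (cat.), base-washed sealed tube, 130 °C
Reagents that add atoms: none
Why: The electron-poor aldehyde C1=O2 adds suprafacially across the s-cis diene C9=C5–C4=C3 in a concerted but asynchronous [4+2] process in which the C1–C9 bond leads, an intramolecular carbonyl (oxa) Diels–Alder reaction of the kind known for glyoxylates with 2,3-dialkyl dienes and for tethered dienals. The pyran ring (C1, O2, C3, C4, C5, C9) closes as the six-membered ring of the cycloaddition, and the γ-lactone (O8, ester carbon, C1, C9, C8) closes because the three-atom tether links the diene terminus C9 to C1, which requires the ester to leave its extended conformer for the lactone-like one. C9 is controlled by the tether: O8 stands on the α face of C8, so C1 can reach only the α face of C9 and H9 ends β. C1 is controlled by the tether-endo transition state, the only one leading to the unstrained cis-fused lactone, which puts the carboxyl carbon α and H1 β, and this centre is replaced in step 17. The regiochemistry (C1 to C9, O2 to C3) is enforced by the tether length and is not opposed electronically, because the ring alkyl group on C5 is a better donor than the CH2OTBS group on C4. The reaction has to outrun the carbonyl-ene path (C1–C9 bond with hydrogen transfer from C6 to O2) and ionisation of the tertiary allylic ester, which is why it is run hot, dilute and free of Lewis and Brønsted acids.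

Step 13
Reactants: 15 tricyclic cycloadduct
Product: 16 C11 alcohol of the cycloadduct
Conditions: pyridinium p-toluenesulfonate (cat.), MeOH, rt
Reagents that add atoms: none
Why: Acid-catalysed methanolysis of silyl ethers distinguishes the open allylic primary TBS ether on C11 from the neopentyl-type TBS ether on C10.

Step 14
Reactants: 16 C11 alcohol of the cycloadduct
Product: 19 4-methylene lactone (C4=C11 exocyclic alkene; H5 β; cis ring fusion), via allylic sulfonylhydrazine 17 (not isolated), via allylic diazene 18 (not isolated)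
Conditions: NBSH, PPh3, DEAD, THF, −30 °C to rt
Reagents that add atoms: none
Why: The Myers reductive transposition proceeds by Mitsunobu alkylation of NBSH, loss of sulfinic acid and retro-ene loss of N2 from the allylic diazene; it moves the double bond to C4=C11 and delivers hydrogen to C5 from the convex β face, because the lactone bridge covers the α face, which sets the cis ring fusion.

Step 15
Reactants: 19 4-methylene lactone
Product: 20 lithium 1α-carboxylate with free 8α-hydroxyl
Conditions: LiOH (1.0 equiv), THF/H2O, rt; freeze-drying, no acidification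
Reagents that add atoms: lithium hydroxide, [Li+].[OH-]
Why: Saponification opens the activated α-alkoxy-γ-lactone, and the product is kept as its lithium salt because the free γ-hydroxy acid would close again.

Step 16
Reactants: 21 (R)-3-methylpentanoic acid
Product: 22 lead tetrakis[(R)-3-methylpentanoate]
Conditions: Pb(OAc)4, 21 (4.4 equiv), toluene, 40 °C, reduced pressure (removal of AcOH)
Reagents that add atoms: lead tetraacetate, CC(=O)O[Pb](OC(C)=O)(OC(C)=O)OC(C)=O
Why: Carboxylate ligand exchange at tetravalent lead, driven by removal of the more volatile acetic acid, ensures that the only carboxylate present in step 17 is the wanted one.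

Step 17
Reactants: 20 lithium 1α-carboxylate; 22 lead tetrakis[(R)-3-methylpentanoate]
Product: 23 1β-[(R)-3-methylpentanoyloxy] acylal (1S) with 7-OPMB, 8-OH, 10-OTBS and the 4-methylene group
Conditions: 22 (1.2 equiv), benzene, rt to 40 °C, N2, dark
Reagents that add atoms: lead tetrakis[(R)-3-methylpentanoate] 22, CC[C@@H](C)CC(=O)O[Pb](OC(=O)C[C@H](C)CC)(OC(=O)C[C@H](C)CC)OC(=O)C[C@H](C)CC
Why: In this Kochi-type oxidative decarboxylation of an α-alkoxy carboxylate the C1 radical is oxidised to the oxocarbenium ion and captured by 3-methylpentanoate on the convex β face, anti to the C9–C8 bond, which resets C1 to the target configuration at a stage where no oxidisable enol ether is present.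

Step 18
Reactants: 23 1β-acylal with 7-OPMB
Product: 24 7β-alcohol
Conditions: DDQ, CH2Cl2/pH 7 buffer, 0 °C
Reagents that add atoms: none
Why: Oxidative PMB cleavage with DDQ in buffered medium frees O7 alone, while the silyl ether, the acylal and the 1,1-disubstituted alkene should persist.

Step 19
Reactants: 25 4-(tert-butyldimethylsilyloxy)benzaldehyde
Product: 26 1-(2,2-dibromovinyl)-4-(tert-butyldimethylsilyloxy)benzene
Conditions: CBr4, PPh3, CH2Cl2, 0 °C
Reagents that add atoms: carbon tetrabromide, BrC(Br)(Br)Br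
Why: This is the first stage of the Corey–Fuchs sequence, dibromo-olefination of an aromatic aldehyde, which the aryl silyl ether tolerates.

Step 20
Reactants: 26 1-(2,2-dibromovinyl)-4-(tert-butyldimethylsilyloxy)benzene
Product: 28 3-[4-(tert-butyldimethylsilyloxy)phenyl]prop-2-ynoic acid, via lithium acetylide 27 (not isolated)
Conditions: n-BuLi (2.1 equiv), THF, −78 °C; CO2; then dilute HCl
Reagents that add atoms: carbon dioxide, O=C=O
Why: The second stage of the Corey–Fuchs sequence (bromine–lithium exchange and 1,2-shift to the alkyne) is followed by carboxylation of the lithium acetylide.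

Step 21
Reactants: 24 7β-alcohol; 28 3-[4-(tert-butyldimethylsilyloxy)phenyl]prop-2-ynoic acid
Product: 29 7-O-arylpropiolate
Conditions: DCC, DMAP (cat.), CH2Cl2, 0 °C
Reagents that add atoms: 3-[4-(tert-butyldimethylsilyloxy)phenyl]prop-2-ynoic acid 28, OC(=O)C#Cc1ccc(O[Si](C)(C)C(C)(C)C)cc1
Why: Steglich esterification reaches the secondary O7–H while the tertiary O8–H stays inert, and the rod-like alkynoic acid removes any risk of Z to E leakage during acylation of this crowded alcohol.

Step 22
Reactants: 29 7-O-arylpropiolate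
Product: 30 7-O-[(Z)-4-(tert-butyldimethylsilyloxy)cinnamate]
Conditions: H2 (1 atm), Pd/CaCO3 poisoned with Pb(OAc)2, quinoline, EtOAc, rt
Reagents that add atoms: none
Why: Lindlar semihydrogenation adds H2 syn to the alkynoate and so fixes the Z-cinnamate, while the 1,1-disubstituted alkene is not reduced on the poisoned catalyst.

Step 23
Reactants: 30 7-O-(Z)-cinnamate with the 4-methylene group
Product: 31 4,11-epoxide (spiro-oxirane, drawn as the β-oxide)
Conditions: dimethyldioxirane (acetone solution), CH2Cl2, −20 to 0 °C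
Reagents that add atoms: dimethyldioxirane, CC1(C)OO1
Why: Electrophilic epoxidation with a neutral dioxirane selects the electron-rich C4=C11 alkene over the conjugated Z-enoate and returns the C11 oxygen, and the new centre C4 is erased in step 24.

Step 24
Reactants: 31 4,11-epoxide
Product: 32 10-O,4'-O-bis-TBS ether of the target (C3=C4 enol ether, free 11-OH)
Conditions: Cp2TiCl2 (2.5 equiv), Zn dust, THF, rt; then H2O
Reagents that add atoms: none
Why: In this titanocene-mediated isomerisation of an epoxide to an allylic alcohol, Cp2TiCl opens the oxirane by single-electron transfer to the tertiary C4 radical and a second trivalent titanium removes a β-hydrogen from the less hindered and weaker C3–H rather than from the ring-fusion C5–H, which gives the enol ether under neutral conditions.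

Step 25
Reactants: 32 bis-TBS ether of the target
Product: 33 target CNP0217341.1
Conditions: HF·pyridine, excess pyridine, THF, 0 °C to rt
Reagents that add atoms: none
Why: Fluoride-mediated desilylation of the aryl and primary TBS ethers is run in pyridine-buffered medium to spare the enol ether, the acylal and the Z-enoate and to suppress an O7 to O10 acyl shift.

Compound list
1 | 2-deoxy-D-ribose (open-chain form drawn) | O=CC[C@H](O)[C@H](O)CO | starting material
2 | dimethyl (1-diazo-2-oxopropyl)phosphonate | CC(=O)C(=[N+]=[N-])P(=O)(OC)OC | starting material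
3 | (2R,3S)-hex-5-yne-1,2,3-triol | C#CC[C@H](O)[C@H](O)CO | intermediate
4 | (2R,4S,5R)-2-(4-methoxyphenyl)-4-(prop-2-yn-1-yl)-1,3-dioxan-5-ol | C#CC[C@@H]1O[C@H](c2ccc(OC)cc2)OC[C@H]1O | intermediate
5 | (2R,4S,5R)-4-(4-hydroxybut-2-yn-1-yl)-2-(4-methoxyphenyl)-1,3-dioxan-5-ol | OCC#CC[C@@H]1O[C@H](c2ccc(OC)cc2)OC[C@H]1O | intermediate
6 | (2R,3S)-3-(4-methoxybenzyloxy)hept-5-yne-1,2,7-triol | OCC#CC[C@H](OCc1ccc(OC)cc1)[C@H](O)CO | intermediate
7 | (2R,3S)-1,7-bis(TBS-oxy)-3-(PMB-oxy)hept-5-yn-2-ol | CC(C)(C)[Si](C)(C)OCC#CC[C@H](OCc1ccc(OC)cc1)[C@H](O)CO[Si](C)(C)C(C)(C)C | intermediate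
8 | (3S)-1,7-bis(TBS-oxy)-3-(PMB-oxy)hept-5-yn-2-one | CC(C)(C)[Si](C)(C)OCC#CC[C@H](OCc1ccc(OC)cc1)C(=O)CO[Si](C)(C)C(C)(C)C | intermediate
9 | (3R,4S)-8-(TBS-oxy)-3-(TBS-oxymethyl)-4-(PMB-oxy)oct-1-en-6-yn-3-ol | CC(C)(C)[Si](C)(C)OCC#CC[C@H](OCc1ccc(OC)cc1)[C@](O)(CO[Si](C)(C)C(C)(C)C)C=C | intermediate
10 | dienol, (1R,5S)-1-(TBS-oxymethyl)-3-[3-(TBS-oxy)prop-1-en-2-yl]-5-(PMB-oxy)cyclopent-2-en-1-ol | C=C(CO[Si](C)(C)C(C)(C)C)C1=C[C@@](O)(CO[Si](C)(C)C(C)(C)C)[C@@H](OCc2ccc(OC)cc2)C1 | intermediate
11 | acetoxyacetyl chloride | CC(=O)OCC(=O)Cl | starting material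
12 | O8 acetoxyacetate of dienol 10 | C=C(CO[Si](C)(C)C(C)(C)C)C1=C[C@@](OC(=O)COC(C)=O)(CO[Si](C)(C)C(C)(C)C)[C@@H](OCc2ccc(OC)cc2)C1 | intermediate
13 | O8 glycolate of dienol 10 | C=C(CO[Si](C)(C)C(C)(C)C)C1=C[C@@](OC(=O)CO)(CO[Si](C)(C)C(C)(C)C)[C@@H](OCc2ccc(OC)cc2)C1 | intermediate
14 | O8 glyoxylate of dienol 10 (key-step precursor) | C=C(CO[Si](C)(C)C(C)(C)C)C1=C[C@@](OC(=O)C=O)(CO[Si](C)(C)C(C)(C)C)[C@@H](OCc2ccc(OC)cc2)C1 | intermediate
15 | tricyclic cycloadduct (C4=C5, α-face O8–C1 lactone, H1 β, H9 β) | O=C1O[C@]2(CO[Si](C)(C)C(C)(C)C)[C@@H](OCc3ccc(OC)cc3)CC4=C(CO[Si](C)(C)C(C)(C)C)CO[C@H]1[C@H]24 | intermediate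
16 | C11 alcohol of the cycloadduct | O=C1O[C@]2(CO[Si](C)(C)C(C)(C)C)[C@@H](OCc3ccc(OC)cc3)CC4=C(CO)CO[C@H]1[C@H]24 | intermediate
17 | allylic N-(2-nitrobenzenesulfonyl)hydrazine at C11 (not isolated) | O=C1O[C@]2(CO[Si](C)(C)C(C)(C)C)[C@@H](OCc3ccc(OC)cc3)CC4=C(CN(N)S(=O)(=O)c5ccccc5[N+](=O)[O-])CO[C@H]1[C@H]24 | intermediate
18 | allylic diazene at C11 (not isolated) | O=C1O[C@]2(CO[Si](C)(C)C(C)(C)C)[C@@H](OCc3ccc(OC)cc3)CC4=C(CN=N)CO[C@H]1[C@H]24 | intermediate
19 | 4-methylene lactone (H5 β, H9 β) | O=C1O[C@]2(CO[Si](C)(C)C(C)(C)C)[C@@H](OCc3ccc(OC)cc3)C[C@@H]4C(=C)CO[C@H]1[C@H]24 | intermediate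
20 | lithium 1α-carboxylate, 8α-OH free | [Li+].[O-]C(=O)[C@H]1OCC(=C)[C@H]2C[C@H](OCc3ccc(OC)cc3)[C@](O)(CO[Si](C)(C)C(C)(C)C)[C@@H]12 | intermediate
21 | (R)-3-methylpentanoic acid | CC[C@@H](C)CC(=O)O | starting material
22 | lead tetrakis[(R)-3-methylpentanoate] | CC[C@@H](C)CC(=O)O[Pb](OC(=O)C[C@H](C)CC)(OC(=O)C[C@H](C)CC)OC(=O)C[C@H](C)CC | intermediate
23 | 1β-[(R)-3-methylpentanoyloxy] acylal, 7-OPMB, 10-OTBS, 4-methylene | CC[C@@H](C)CC(=O)O[C@@H]1OCC(=C)[C@H]2C[C@H](OCc3ccc(OC)cc3)[C@](O)(CO[Si](C)(C)C(C)(C)C)[C@@H]12 | intermediate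
24 | 7β-alcohol | CC[C@@H](C)CC(=O)O[C@@H]1OCC(=C)[C@H]2C[C@H](O)[C@](O)(CO[Si](C)(C)C(C)(C)C)[C@@H]12 | intermediate
25 | 4-(tert-butyldimethylsilyloxy)benzaldehyde | O=Cc1ccc(O[Si](C)(C)C(C)(C)C)cc1 | starting material
26 | 1-(2,2-dibromovinyl)-4-(tert-butyldimethylsilyloxy)benzene | BrC(Br)=Cc1ccc(O[Si](C)(C)C(C)(C)C)cc1 | intermediate
27 | lithium [4-(tert-butyldimethylsilyloxy)phenyl]acetylide (not isolated) | [Li]C#Cc1ccc(O[Si](C)(C)C(C)(C)C)cc1 | intermediate
28 | 3-[4-(tert-butyldimethylsilyloxy)phenyl]prop-2-ynoic acid | OC(=O)C#Cc1ccc(O[Si](C)(C)C(C)(C)C)cc1 | intermediate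
29 | 7-O-arylpropiolate | CC[C@@H](C)CC(=O)O[C@@H]1OCC(=C)[C@H]2C[C@H](OC(=O)C#Cc3ccc(O[Si](C)(C)C(C)(C)C)cc3)[C@](O)(CO[Si](C)(C)C(C)(C)C)[C@@H]12 | intermediate
30 | 7-O-[(Z)-4-(TBS-oxy)cinnamate], 4-methylene | CC[C@@H](C)CC(=O)O[C@@H]1OCC(=C)[C@H]2C[C@H](OC(=O)/C=C\c3ccc(O[Si](C)(C)C(C)(C)C)cc3)[C@](O)(CO[Si](C)(C)C(C)(C)C)[C@@H]12 | intermediate
31 | 4,11-epoxide (β-oxide drawn) | CC[C@@H](C)CC(=O)O[C@@H]1OC[C@@]3(CO3)[C@H]2C[C@H](OC(=O)/C=C\c4ccc(O[Si](C)(C)C(C)(C)C)cc4)[C@](O)(CO[Si](C)(C)C(C)(C)C)[C@@H]12 | intermediate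
32 | 10-O,4'-O-bis-TBS ether of the target | CC[C@@H](C)CC(=O)O[C@@H]1OC=C(CO)[C@H]2C[C@H](OC(=O)/C=C\c3ccc(O[Si](C)(C)C(C)(C)C)cc3)[C@](O)(CO[Si](C)(C)C(C)(C)C)[C@@H]12 | intermediate
33 | CNP0217341.1 | CC[C@@H](C)CC(=O)O[C@@H]1OC=C(CO)[C@H]2C[C@H](OC(=O)/C=C\c3ccc(O)cc3)[C@](O)(CO)[C@@H]12 | target

Total step count: 25. Longest linear sequence: 22 (steps 1–15, 17, 18, 21–25).

Steps most likely to fail

Step 12. Transfer of a C6 hydrogen to O2 (carbonyl-ene reaction) may outrun closure of O2 on C3, or the ester may stay in its extended conformer so that the aldehyde oligomerises. The fallback sets out from 14 and makes the ene reaction the intended event (Me2AlCl, CH2Cl2, −78 °C). This forms the C1–C9 bond and the lactone and gives the α-hydroxy lactone with a C5=C6/C4=C3 diene, ene adduct F1. A palladium-catalysed intramolecular 1,4-oxyacetoxylation of that diene (Pd(OAc)2, benzoquinone, LiOAc, AcOH/acetone) would then bond O2 to C3 and place an acetate on C6, giving 6-acetoxy cycloadduct F2. Hydride substitution of the allylic acetate at its less hindered end (Pd(PPh3)4, NaBH4, THF) comes back to the route at 15.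

Step 17. The hydroxy carboxylate may close back to the lactone, tetravalent lead may attack the free O8 hydroxyl or the alkene, or capture at C1 may show poor facial selectivity. The fallback sets out from lactone 19 and avoids the hydrolysis altogether. i-Bu2AlH (CH2Cl2, −78 °C) gives tether lactol F3. Exchange of PhI(OAc)2 with 21 gives bis(acyloxy)iodobenzene F4. F3, F4 and I2 under visible light generate the lactol alkoxy radical, whose β-scission (Suárez-type fragmentation) cuts the bond between C1 and the tether carbon. The C1 radical is oxidised and captured by the carboxylate while O8 keeps the tether carbon as a formate, giving 8-O-formyl acylal F5. KHCO3 in aqueous MeOH removes the formate and comes back to the route at 23.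

Step 24. Hydrogen removal may occur at C5 or C11 instead of C3, or the tertiary radical may simply be reduced. The fallback sets out from 31. InCl3 (cat., THF) triggers the Meinwald rearrangement (1,2-hydride shift) to 4-formyl compound F6. TMSOTf/Et3N gives bis-TMS enol ether F7, in which O8 is silylated as well. DDQ with 2,6-lutidine abstracts hydride from C3, the only allylic position whose cation is stabilised by both O2 and the silyloxy group, and gives 3-alkoxy-enal F8. Luche reduction (NaBH4, CeCl3·7H2O, MeOH), in which the weakly acidic methanol also sheds the tertiary TMS ether, comes back to the route at 32.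

Further compounds
F1 | step 12 | ene adduct (α-hydroxy-γ-lactone, C5=C6 and C4=C3 diene) | O=C1O[C@]2(CO[Si](C)(C)C(C)(C)C)[C@@H](OCc3ccc(OC)cc3)C=C(C(=C)CO[Si](C)(C)C(C)(C)C)[C@@H]2[C@@H]1O
F2 | step 12 | 6-acetoxy cycloadduct (C6 epimer of no consequence) | O=C1O[C@]2(CO[Si](C)(C)C(C)(C)C)[C@@H](OCc3ccc(OC)cc3)C(OC(C)=O)C4=C(CO[Si](C)(C)C(C)(C)C)CO[C@H]1[C@H]24
F3 | step 17 | tether lactol (anomers) | OC1O[C@]2(CO[Si](C)(C)C(C)(C)C)[C@@H](OCc3ccc(OC)cc3)C[C@@H]4C(=C)CO[C@H]1[C@H]24
F4 | step 17 | bis[(R)-3-methylpentanoyloxy]iodobenzene | CC[C@@H](C)CC(=O)OI(OC(=O)C[C@H](C)CC)c1ccccc1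
F5 | step 17 | 8-O-formyl acylal | CC[C@@H](C)CC(=O)O[C@@H]1OCC(=C)[C@H]2C[C@H](OCc3ccc(OC)cc3)[C@](OC=O)(CO[Si](C)(C)C(C)(C)C)[C@@H]12
F6 | step 24 | 4-formyl compound (C4 epimers) | CC[C@@H](C)CC(=O)O[C@@H]1OCC(C=O)[C@H]2C[C@H](OC(=O)/C=C\c3ccc(O[Si](C)(C)C(C)(C)C)cc3)[C@](O)(CO[Si](C)(C)C(C)(C)C)[C@@H]12
F7 | step 24 | bis-TMS enol ether | CC[C@@H](C)CC(=O)O[C@@H]1OCC(=CO[Si](C)(C)C)[C@H]2C[C@H](OC(=O)/C=C\c3ccc(O[Si](C)(C)C(C)(C)C)cc3)[C@](O[Si](C)(C)C)(CO[Si](C)(C)C(C)(C)C)[C@@H]12
F8 | step 24 | 3-alkoxy-enal (8-O-TMS) | CC[C@@H](C)CC(=O)O[C@@H]1OC=C(C=O)[C@H]2C[C@H](OC(=O)/C=C\c3ccc(O[Si](C)(C)C(C)(C)C)cc3)[C@](O[Si](C)(C)C)(CO[Si](C)(C)C(C)(C)C)[C@@H]12
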